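The data were generated by integration on assumed constants; noise was put on by code.

Oak is where I began, and the flasks now asked about differ from it mainly in how the charge goes in.

| setting | oak | birch | elm | ash | amber | red | green | ochre |
|---|---|---|---|---|---|---|---|---|
| starting material | 20 mM | 10 mM | 40 mM | 20 mM | 20 mM | 20 mM (fed, over 15 h) | 20 mM | 20 mM (fed, over 6.0 d) |
| second substrate | 40 mM | 40 mM | 40 mM | 40 mM | 40.0 mM | 40.0 mM | 40.0 mM | 40.0 mM |
| partner | 22 mM | 22 mM | 22 mM | 22 mM | 22.0 mM (fed, over 6.0 d) | 22.0 mM | 22.0 mM | 22.0 mM |
| protic impurity | 0.40 mM | 0.40 mM | 0.40 mM | 0.80 mM | 0.400 mM | 0.400 mM | 0.400 mM | 0.400 mM |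
| free catalyst | 100 µM | 100 µM | 100 µM | 100 µM | 100 µM | 100 µM | 100 µM | 100 µM |
| remark | run made earlier | run made earlier | run made earlier | run made earlier | all else is in the flask from the start; the feed brings no volume worth counting | all else is in the flask from the start; the feed brings no volume worth counting | everything together at the start | all else is in the flask from the start; the feed brings no volume worth counting |
| time |  |  |  |  | 15 d | 15 d | 15 d | 15 d |

- oak (time / d: target / %): 1.67: 12.1; 3.00: 15.4; 5.00: 17.5; 6.00: 17.9; 8.00: 17.8; 10.0: 18.5
- birch (time / d: target / %): 3.00: 17.0; 6.00: 19.7; 10.0: 19.5; 12.0: 20.4; 15.0: 20.5; 20.0: 20.0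
- elm (time / d: target / %): 1.25: 8.9; 4.00: 12.8; 6.00: 14.9; 10.0: 15.5; 15.0: 15.9; 20.0: 15.2
- ash (time / d: target / %): 4.00: 16.7; 8.00: 18.0; 10.0: 17.8; 15.0: 17.9; 20.0: 18.2

(each reading ± 0.5 percentage points)

- the analysis behind the earlier runs scatters by 0.5 percentage points, standard deviation

- the flask with the highest amount of target, in percent of the starting material charged ("all alike" if they lie within 1.5 percentage points) (amber / red / green / ochre / all alike)
- final target, as a percentage of the starting material charged, in amber
- final target, as a percentage of the starting material charged, in red
- final target, as a percentage of the starting material charged, in green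
- final target, as a percentage of the starting material charged, in ochre

Oak flattened at about 18.1% of its starting material, or 3.61 mM of target, although it held more partner than starting material (22 mM against 20 mM). Those numbers do not seem to go together.

I cleared this up with the clock of the rise, the time constant of an exponential approach to the plateau. Oak's reading at 1.67 d gives about 1.51 d. Elm, with twice oak's starting material, gives about 1.47 d. So I supposed that partner was the limiting reagent and that second substrate, charged at 40 mM, took most of it on this clock. Target would then form roughly in proportion to c(starting material) while partner went.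

In ochre the steady feed makes c(starting material) rise nearly linearly, and integrating that against the exponential loss of partner has a closed form. For ochre's 6.0 d it gives 24.7%. This is the feed share: the mean part of the charge present while partner goes, equal to the clock over the feed time, times the part of the partner gone when the feed ends. I therefore reckoned 4.45% for ochre. Red's 15 h gives a share of 81.9%, hence 14.8%, and green repeats oak. Amber feeds partner instead, so the share gave me no number for it.

The forecast, on other grounds than mine, named green highest, with green 18%, red 15%, amber 17% and ochre 5%, and said “Ochre feeds into a dying catalyst”.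

Green came out highest: green 18.2%, red 16.1%, amber 15.3%, ochre 6.37%. At 15.0 d green held 0.0239% of its partner. Ochre's share times green's result is 4.50%, which is 1.9 percentage points under ochre's result.

    starting material + free catalyst ⇌ catalyst intermediate A (K = 65.5 M⁻¹, k = 423 M⁻¹ h⁻¹)
    second substrate + free catalyst ⇌ catalyst intermediate B (K = 763 M⁻¹, k = 597 M⁻¹ h⁻¹)
    partner + catalyst intermediate A → free catalyst + target (k = 400 M⁻¹ h⁻¹)
    partner + catalyst intermediate B → free catalyst + second product (k = 239 M⁻¹ h⁻¹)
    starting material + protic impurity → quenched substrate (k = 36.8 M⁻¹ h⁻¹)

Ochre's neighbour, charged with 0.040 mM of free catalyst instead of 100 µM, takes the same reckoning. I stretched the clock in proportion, to 3.77 d, so the neighbour's feed share is 50.0%, larger than ochre's. With green's result this gives 9.10% of target. The neighbour gave 10.9%, and at 15.0 d it still held 4.04% of its partner.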